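Before charging beta we have to decide one thing: does 0.0400 M of Pdt put in at the start cost anything? The forecast and I read the same runs and disagree.

| flask | Sbt | Ctl | Pdt | time |
|---|---|---|---|---|
| alpha | 0.0800 M | 8.00 × 10⁻⁴ M |  |  |
| delta | 0.0320 M | 8.00 × 10⁻⁴ M |  |  |
| eta | 0.0800 M | 0.00120 M |  |  |
| gamma | 0.160 M | 8.00 × 10⁻⁴ M |  |  |
| beta | 0.0800 M | 8.00 × 10⁻⁴ M | 0.0400 M | 30 min |

| alpha run: time / min | alpha run: [Pdt] / M | delta run: time / min | delta run: [Pdt] / M | eta run: time / min | eta run: [Pdt] / M | gamma run: time / min | gamma run: [Pdt] / M |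
|---|---|---|---|---|---|---|---|
| 5.0 | 0.01554 | 5.0 | 0.01239 | 5.0 | 0.02708 | 5.0 | 0.01459 |
| 10 | 0.02428 | 10 | 0.01831 | 10 | 0.03820 | 10 | 0.02532 |
| 15 | 0.03035 | 15 | 0.02132 | 15 | 0.04517 | 15 | 0.03274 |
| 20 | 0.03406 | 20 | 0.02400 | 20 | 0.04883 | 20 | 0.03710 |
| 25 | 0.03707 | 25 | 0.02473 | 25 | 0.05164 | 25 | 0.04102 |
| 30 | 0.03920 | 30 | 0.02553 | 30 | 0.05357 | 30 | 0.04386 |

(readings scatter by 2 × 10⁻⁴ M)

- apparent order in [Ctl] of the starting rate, round the charge of the alpha run (the rate where two percent of its Sbt have turned into Pdt)
- apparent order in [Sbt] of the starting rate, round the charge of the alpha run (the rate where two percent of its Sbt have turned into Pdt) (one fixed amount of Pdt, the same in the runs compared)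
- Pdt in the beta run at 30 min, as a share of the Sbt charged

- Overall: Sbt -> Pdt, with Ctl as catalyst.
- Constant volume, constant temperature.
- A reading of a species includes what of it is bound.
- An order is taken over about fifteen percent of the charge, up and down.
- A share of Pdt counts the Pdt that was charged too.

The forecast follows the clock: “the decay looks like time-driven catalyst loss, not product inhibition”. A fresh charge is then a fresh run, so beta adds about 0.037 M of Pdt to what it was given. It says 1.65 for the order in Ctl, −0.05 for the order in Sbt and 96% for beta's Pdt share at 30 min, the share one gets if the loaded catalyst dies.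

I follow the load: the rate goes with the Pdt present, which is product inhibition. So I want a flask already standing at beta's Pdt, and eta passes there, with 0.03820 M at 10 min.

Eta has more Ctl, so I need the order first. Alpha holds 0.02428 M at 10 min, while eta holds more, 0.02708 M, at 5.0 min. Equal Pdt therefore comes sooner by a clock ratio above 2.00, for 1.50 times the Ctl. If the rate goes with the Pdt present, that puts the order in Ctl above about 1.71, and I commit to 2.

Eta's slope across that point, divided by the Ctl ratio squared, gives ρ, the load rate, meaning the rate of a flask with alpha's Ctl at about beta's starting Pdt: 8.04 × 10⁻⁴ M min⁻¹. At 10 min eta holds at most 0.0418 M of Sbt against beta's 0.0800 M. But gamma, with 0.160 M of Sbt, holds less Pdt at 5.0 min than alpha with 0.0800 M, so I carry ρ over to beta unchanged.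

Alpha across the same 5.0 min to 15 min, with less Pdt at 10 min than eta, runs at 0.00148 M min⁻¹, faster than ρ, so by my reckoning equal clocks do not give equal rates at equal Ctl. Holding ρ for 30 min on top of the charge, I expect 80.2%.

The flask gives 75.5% for beta's Pdt share at 30 min, with 2.0 for the order in Ctl and −0.18 for the order in Sbt.

    Ctl + Sbt ⇌ Ctl.Sbt, settled at all times (20.50 L mol⁻¹)
    Ctl.Sbt + Ctl → Pdt + 2 Ctl (27540 L mol⁻¹ min⁻¹)
    2 Sbt → Q (0.4308 L mol⁻¹ min⁻¹)
    Ctl + Pdt ⇌ Ctl.Pdt, settled at all times (50.80 L mol⁻¹)

The forecast stands above that, and mine stands 4.7 percentage points above it. Where 2 percent of alpha's Sbt have turned into Pdt, eta runs at 2.2 times alpha's rate. Beta made 0.0204 M, a mean of 6.80 × 10⁻⁴ M min⁻¹, which is 0.846 of ρ. The clock view keeps one region, the late stretch of alpha: between 25 min and 30 min, holding about the Pdt that eta held at 10 min, alpha runs at 4.26 × 10⁻⁴ M min⁻¹, or 0.530 of ρ.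

The earlier runs and the new flask were generated by integration from invented constants; the scatter is artificial.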